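4 questions stand open, and they come down to one decision: what do we do to the grey flask at 8.0 d?

| setting | grey | teal | flask |
|---|---|---|---|
| L | 1 M | 1 M | 1.0 M |
| G | 1.05 M | 1.05 M | 1.05 M |
| D | 0.10 M | 0.050 M | 0.100 M |
| remark | the very flask that is asked about, followed so far | run made earlier |  |
| time |  |  | 8.0 d |

| run | time / d | J / % | L / % |
|---|---|---|---|
| grey | 0.625 | 50.2 | 33.0 |
| grey | 1.67 | 57.3 | 22.8 |
| grey | 3.00 | 60.4 | 20.6 |
| grey | 8.00 | 61.6 | 17.7 |
| teal | 0.500 | 46.0 | 35.6 |
| teal | 1.25 | 54.9 | 25.6 |
| teal | 2.50 | 60.4 | 19.8 |
| teal | 4.00 | 62.2 | 17.6 |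

(readings scatter by 1 percentage point)

- Tuesday's: change nothing and wait 15 d more
- Friday's: at 8.0 d add G, 50.0 % of the amount charged, then wait 15 d
- Monday's: at 8.0 d add L, 50.0 % of the amount charged, then wait 15 d

* J, in percent of the L first charged, at 8.0 d
* which option adds most J ("none" when 2 percentage points or less is all one gets) (Tuesday's / Friday's / Monday's / none)
* J present, in percent of the L first charged, after Tuesday's
* J present, in percent of the L first charged, after Monday's

- for J the Q are counted in
- as a solid, counted per litre of solution: Q
- the volume of additions can be left aside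
- what may be going on: G + D -> E; L + 2 G -> X; Q <-> J; L + G -> J

L can leave by L + G -> J or by L + 2 G -> X. We take the last grey reading and count the L turned, 82.3 % of the charge:

G price = 2 − 61.6 % / 82.3 % = 1.25

This number, read from scattered readings, is the G spent in these two steps per L turned, the G price. Its zero is 1, the case where turned L ends in J. G taken by D is not counted in it, and any such G would lower the figures below. The last teal reading, taken at 4.00 d with half the D, gives 1.25, so the price reads alike in the two runs.

Now we ask what the G charge can buy in the grey flask:

L turned = 1.05 M / 1.25 = 0.839 M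

J ceiling = 62.8 %

This is less than the L charged, so G is the limiting reagent. We commit to J near 61.6 % at 8.0 d. Tuesday's and Monday's bring no G, and at this price the ceiling stands 1.2 percentage points above the reading, less than the 2 points that counts.

Friday's brings 0.525 M of G. The L at the last grey reading costs:

G needed = 1.25 × [L] = 1.25 × 0.177 M = 0.222 M

That is less than the addition, so at the same price we reckon a gain in J of 13 points. We charge G.

The forecast gave 61.8 % (60.6 % to 63 %), 62.4 % after Tuesday's and 62.6 % after Monday's, and it chose Friday's: "Adding 0.525 M G consumes the remaining 0.17 M L at about 75% selectivity, giving J near 74%."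

The flask gives 60.9 % at 8.0 d. Tuesday's adds 0.011 points, Monday's 0.012 points and Friday's 16 points, so the choice is Friday's.

    G + D → E (k = 0.110 M⁻¹ h⁻¹)
    L + 2 G → X (k = 0.110 M⁻² h⁻¹)
    Q ⇌ J, rate k3*(cs3 - [J]) while solid is left; crystals form when [J] > cs3 (solubility = 12.0 mM, k = 1.70 h⁻¹)
    L + G → J (k = 0.160 M⁻¹ h⁻¹)

At 8.00 d, 0.0120 % of the charged G is free, beside 20.0 % of the L. Now take the neighbour flask with 0.40 M of L and the other charges as here. Our price asks 0.500 M of G for its L. If its D goes too, that takes 0.100 M more, so 42.9 % of the G should stay. At 8.00 d that flask stands with L at 0 %, D at 0.00914 % and G at 40 %.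

(Readings and results are calculated for substances that don't exist, and the scatter is random.)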